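**Retrosynthetic overview**
1. Megaphone 15 ⇐ enone 12 + allyl bromide 13: the quaternary C6 centre is made last, by C-allylation of the alkoxide–dienolate dianion.
2. 12 ⇐ saturated hydroxy ketone 10 (Saegusa desaturation); 10 ⇐ γ-keto aldehyde 6 + aryl metal (Felkin addition sets the benzylic carbinol).
3. Key disconnection C6–C7 (1,4-dicarbonyl, two α-carbons joined): 6 ⇐ propanal 4, used as an α-carbonyl cation equivalent through its enamine radical cation, + enol silane 3.
4. 3 ⇐ 4-methoxycyclohexanone 1 by enantioselective deprotonation (sets the methoxy-bearing centre).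
5. Rings: the carbocycle is bought as 1 and the arene as 7; no ring is formed in the route.

Assumption: lithium (R,R)-bis(1-phenylethyl)amide deprotonates 1 in the same enantiotopic sense as it does 4-tert-butylcyclohexanone, giving the (S)-enol silane; if the sense were opposite, the (S,S)-amide would be used.

**Step 1**
Reactants: 1 4-methoxycyclohexanone
Product: 3 (S)-[(4-methoxycyclohex-1-en-1-yl)oxy]trimethylsilane, via lithium enolate 2 (not isolated)
Conditions: (R,R)-bis(1-phenylethyl)amine, n-BuLi, THF, −78 °C; TMSCl, then 1, −100 °C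
Reagents that add atoms: chlorotrimethylsilane, C[Si](C)(C)Cl
Why: Simpkins–Koga enantioselective deprotonation with in situ silyl trapping (Corey internal quench), in which the C2-symmetric chiral lithium amide distinguishes the two enantiotopic axial α-protons of the chair of 1 and so fixes the methoxy-bearing carbon as a stereocentre (megaphone C4).

**Step 2**
Reactants: 3 (S)-[(4-methoxycyclohex-1-en-1-yl)oxy]trimethylsilane (2 equiv); 4 propanal
Product: 6 (2S)-2-[(5S)-5-methoxy-2-oxocyclohexyl]propanal (mixture of epimers at ring C1), via enamine 5 (not isolated)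
Conditions: (2R,5R)-5-benzyl-2-tert-butyl-3-methylimidazolidin-4-one·TFA (20 mol %), CAN (2.2 equiv), 2,6-di-tert-butylpyridine, H2O, DME, −20 °C
Reagents that add atoms: water, O
Why: Proposed new method: SOMO organocatalysis, closest known reaction the imidazolidinone/CAN α-enolation of aldehydes with acyclic enol silanes — CAN oxidises enamine 5 to its 3π-electron radical cation, an α-carbonyl cation (enolonium) equivalent of propanal, whose α-carbon is attacked by the nucleophilic carbon of the cyclic enol silane 3, a second oxidation and loss of silyl give the ketone and hydrolysis releases 6; the benzyl group of the (2R,5R) catalyst covers the Si face of the E-configured radical cation, so the bond forms on the Re face and the aldehyde α-centre is S, while the new ring centre is left as a mixture because it is enolised again in step 5.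

**Step 3**
Reactants: 6 (2S)-2-[(5S)-5-methoxy-2-oxocyclohexyl]propanal; 7 5-bromo-1,2,3-trimethoxybenzene
Product: 10 (4S)-2-[(1R,2S)-1-hydroxy-1-(3,4,5-trimethoxyphenyl)propan-2-yl]-4-methoxycyclohexan-1-one (mixture of C2 epimers), via aryl Grignard reagent 8 (not isolated), via aryltitanium reagent 9 (not isolated)
Conditions: 7, Mg, THF, reflux; ClTi(OiPr)3, −78 → 0 °C; then 6, −78 → −20 °C; H2O
Reagents that add atoms: none
Why: Reetz-type aryltitanium addition, in which the non-basic ArTi(OiPr)3 reacts with the aldehyde and not with the ketone, and Felkin–Anh attack (ring carbon as the large group anti to the incoming aryl, approach past H and not CH3) gives the 1,2-syn carbinol, i.e. the (1R) benzylic centre next to the (2S) methyl centre.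

**Step 4**
Reactants: 10 (4S)-2-[(1R,2S)-1-hydroxy-1-(3,4,5-trimethoxyphenyl)propan-2-yl]-4-methoxycyclohexan-1-one
Product: 12 (4R)-6-[(1R,2S)-1-hydroxy-1-(3,4,5-trimethoxyphenyl)propan-2-yl]-4-methoxycyclohex-2-en-1-one (mixture of C6 epimers), via bis-silyl enol ether 11 (not isolated)
Conditions: LDA (2.3 equiv), TMSCl, THF, −78 °C; Pd(OAc)2 (1.1 equiv), MeCN, rt; 1 M HCl, THF, 0 °C
Reagents that add atoms: none
Why: Saegusa–Ito oxidation, in which LDA removes the kinetically favoured proton of the unsubstituted α-CH2, the benzylic hydroxyl is masked in the same operation as its TMS ether (protecting it from Pd(II)), and Pd(II) converts the enol silane into the enone by β-hydride elimination without forming or touching a stereocentre other than the epimerisable ring α-carbon.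

**Step 5**
Reactants: 12 (4R)-6-[(1R,2S)-1-hydroxy-1-(3,4,5-trimethoxyphenyl)propan-2-yl]-4-methoxycyclohex-2-en-1-one; 13 allyl bromide
Product: 15 megaphone, (4R,6R)-6-allyl-6-[(1R,2S)-1-hydroxy-1-(3,4,5-trimethoxyphenyl)propan-2-yl]-4-methoxycyclohex-2-en-1-one, via dilithium dianion 14 (not isolated)
Conditions: LDA (2.2 equiv), THF, −78 °C; 13, DMPU, −78 → −20 °C; H2O
Reagents that add atoms: none
Why: Fráter–Seebach-type C-alkylation of an alkoxide–enolate dianion, in which only the α′-carbon can be enolised and allyl bromide enters on the enolate face opposite the CH(OLi)Ar group of the adjacent methyl-bearing centre held in its A(1,3)-minimised conformation (C–H eclipsing the enolate), which is also the face trans to the ring methoxy group, so the quaternary centre is formed as (6R).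

**Compound list**
1 | 4-methoxycyclohexanone | COC1CCC(=O)CC1 | starting material
2 | lithium (S)-4-methoxycyclohex-1-en-1-olate | [Li+].[O-]C1=CC[C@@H](OC)CC1 | intermediate
3 | (S)-[(4-methoxycyclohex-1-en-1-yl)oxy]trimethylsilane | C[Si](C)(C)OC1=CC[C@@H](OC)CC1 | intermediate
4 | propanal | CCC=O | starting material
5 | (2R,5R)-5-benzyl-2-tert-butyl-3-methyl-1-[(E)-prop-1-en-1-yl]imidazolidin-4-one (enamine) | CN1[C@H](C(C)(C)C)N(/C=C/C)[C@H](Cc2ccccc2)C1=O | intermediate
6 | (2S)-2-[(5S)-5-methoxy-2-oxocyclohexyl]propanal (ring C1 epimers) | O=C[C@@H](C)C1C[C@@H](OC)CCC1=O | intermediate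
7 | 5-bromo-1,2,3-trimethoxybenzene | COc1cc(Br)cc(OC)c1OC | starting material
8 | (3,4,5-trimethoxyphenyl)magnesium bromide | COc1cc([Mg]Br)cc(OC)c1OC | intermediate
9 | triisopropoxy(3,4,5-trimethoxyphenyl)titanium | COc1cc(cc(OC)c1OC)[Ti](OC(C)C)(OC(C)C)OC(C)C | intermediate
10 | (4S)-2-[(1R,2S)-1-hydroxy-1-(3,4,5-trimethoxyphenyl)propan-2-yl]-4-methoxycyclohexan-1-one (C2 epimers) | O=C1CC[C@H](OC)CC1[C@H](C)[C@@H](O)c2cc(OC)c(OC)c(OC)c2 | intermediate
11 | trimethyl{[(4S)-4-methoxy-6-[(1R,2S)-1-(3,4,5-trimethoxyphenyl)-1-(trimethylsilyloxy)propan-2-yl]cyclohex-1-en-1-yl]oxy}silane | C[Si](C)(C)OC1=CC[C@H](OC)CC1[C@H](C)[C@@H](O[Si](C)(C)C)c2cc(OC)c(OC)c(OC)c2 | intermediate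
12 | (4R)-6-[(1R,2S)-1-hydroxy-1-(3,4,5-trimethoxyphenyl)propan-2-yl]-4-methoxycyclohex-2-en-1-one (C6 epimers) | O=C1C=C[C@H](OC)CC1[C@H](C)[C@@H](O)c2cc(OC)c(OC)c(OC)c2 | intermediate
13 | allyl bromide | C=CCBr | starting material
14 | dilithium (1R,2S)-2-[(5R)-5-methoxy-2-oxidocyclohexa-1,3-dien-1-yl]-1-(3,4,5-trimethoxyphenyl)propan-1-olate | [Li+].[Li+].[O-]C1=C(C[C@@H](OC)C=C1)[C@H](C)[C@@H]([O-])c2cc(OC)c(OC)c(OC)c2 | intermediate
15 | megaphone, (4R,6R)-6-allyl-6-[(1R,2S)-1-hydroxy-1-(3,4,5-trimethoxyphenyl)propan-2-yl]-4-methoxycyclohex-2-en-1-one | C=CC[C@]1([C@H](C)[C@@H](O)c2cc(OC)c(OC)c(OC)c2)C[C@@H](OC)C=CC1=O | target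

**Totals**
Total step count: 5. Longest linear sequence: 5 steps (1 → 3 → 6 → 10 → 12 → 15). The two ring-independent centres (C4 in step 1, C7 in step 2) are set by separate enantioselective steps, so the minor enantiomer from either step ends up in diastereomers that are removed by chromatography at 12 or 15.

**Steps most likely to fail, with fallbacks**

Step 2 is the most uncertain, because a cyclic trisubstituted enol silane has not been shown to intercept the enamine radical cation faster than CAN oxidises or hydrolyses it. The fallback sets out from 3 and comes back at 6, and replaces the catalytic radical-cation coupling with a chiral-pool SN2 on an α-carbonyl cation equivalent. MeLi (THF, 0 °C) cleaves 3 to the lithium enolate 2, which is alkylated with ethyl (S)-2-(trifluoromethanesulfonyloxy)propanoate (from ethyl L-lactate) in THF/DMPU at −78 °C with inversion to give ethyl (2S)-2-[(5S)-5-methoxy-2-oxocyclohexyl]propanoate F1. LiAlH4 reduces ester and ketone to (2S)-2-[(5S)-2-hydroxy-5-methoxycyclohexyl]propan-1-ol F2, and Dess–Martin oxidation of both hydroxyls returns keto aldehyde 6.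

Step 5 may give O-allylation of the alkoxide, slow C-allylation at the hindered carbon, or insufficient facial selectivity. The fallback sets out from 12 and comes back at 15, and replaces the dianion alkylation with a catalyst-controlled Pd decarboxylative allylation. TESCl/imidazole gives (4R)-4-methoxy-6-[(1R,2S)-1-(3,4,5-trimethoxyphenyl)-1-(triethylsilyloxy)propan-2-yl]cyclohex-2-en-1-one F4. LiHMDS/TMEDA then allyl chloroformate gives allyl (4R)-4-methoxy-2-[(1R,2S)-1-(3,4,5-trimethoxyphenyl)-1-(triethylsilyloxy)propan-2-yl]cyclohexa-1,5-dien-1-yl carbonate F5. Pd2(dba)3/(S)-t-BuPHOX in toluene at 30 °C (Tsuji–Stoltz) gives megaphone triethylsilyl ether F6; the known facial sense of this ligand with cyclohexanone enol carbonates matches the (6R) centre and the substrate bias. HF·pyridine then releases 15.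

Step 3 relies on substrate control from an α-methyl centre whose large group is only a secondary ring carbon (itself an epimer mixture), so the Felkin ratio may be modest. The fallback sets out from 6 and comes back at 10, and replaces substrate control with catalyst-controlled aryl transfer. 3,4,5-Trimethoxyphenylboronic acid and Et2Zn (toluene, 60 °C) give ethyl(3,4,5-trimethoxyphenyl)zinc F3, which adds to the aldehyde of 6 at 0 °C in the presence of (−)-MIB (10 mol %). This ligand's Si-face delivery reinforces the Felkin preference and leaves the ketone untouched.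

**Further compounds**
F1 | step 2 | ethyl (2S)-2-[(5S)-5-methoxy-2-oxocyclohexyl]propanoate | CCOC(=O)[C@@H](C)C1C[C@@H](OC)CCC1=O
F2 | step 2 | (2S)-2-[(5S)-2-hydroxy-5-methoxycyclohexyl]propan-1-ol | OC[C@@H](C)C1C[C@@H](OC)CCC1O
F3 | step 3 | ethyl(3,4,5-trimethoxyphenyl)zinc | CC[Zn]c1cc(OC)c(OC)c(OC)c1
F4 | step 5 | (4R)-4-methoxy-6-[(1R,2S)-1-(3,4,5-trimethoxyphenyl)-1-(triethylsilyloxy)propan-2-yl]cyclohex-2-en-1-one | O=C1C=C[C@H](OC)CC1[C@H](C)[C@@H](O[Si](CC)(CC)CC)c2cc(OC)c(OC)c(OC)c2
F5 | step 5 | allyl (4R)-4-methoxy-2-[(1R,2S)-1-(3,4,5-trimethoxyphenyl)-1-(triethylsilyloxy)propan-2-yl]cyclohexa-1,5-dien-1-yl carbonate | C=CCOC(=O)OC1=C(C[C@@H](OC)C=C1)[C@H](C)[C@@H](O[Si](CC)(CC)CC)c2cc(OC)c(OC)c(OC)c2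
F6 | step 5 | megaphone triethylsilyl ether | C=CC[C@]1([C@H](C)[C@@H](O[Si](CC)(CC)CC)c2cc(OC)c(OC)c(OC)c2)C[C@@H](OC)C=CC1=O
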